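**Plan**
- Feature: in the oxolane ring (O1–C2–C3–C4–C5), C2 (aryl) and C3 (CH2OH) form the syn pair of a homoallylic alcohol once C4 is read as an alkene carbon and C5 as a lactone carbonyl.
- Retrosynthesis: remove the silyl group; cut O1–C5 (ether closure of a 1,4-diol, C5 traced back to a lactone carbonyl); cut the aryl–CH bond of the C4 benzyl group (Heck) after reading C4 as an alkene carbon; then cut C2–C3 and the acyl O1–C5 bond together, giving 3,4,5-trimethoxybenzaldehyde and a γ-substituted 2-(methoxycarbonyl)allylboronate made from a Baylis–Hillman acetate.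
- Forward: acyclic boronate (three steps), α-methylene lactone (ring formed), benzylidene lactone, all-cis lactone, 1,4-diol, oxolane (same ring atoms re-closed at the ether level), desilylation.
- Stereochemistry: C2 from the chiral phosphoric acid (aldehyde face); C3 relative to C2 from the chair and the alkene geometry of the boronate; C4 from hydrogenation on the face opposite the C2 and C3 substituents. The target is all-cis, (2R,3R,4R).

Key step: step 4

Assumption: the (R)-configured phosphoric acid is taken to direct the allyl group to the Re face of the aldehyde, as it does with allyl and crotyl pinacol boronates; if the sense proves opposite, the (S)-acid is used with no other change.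

Step 1
Reactants: 1 methyl acrylate; 2 (tert-butyldimethylsilyloxy)acetaldehyde
Product: 3 methyl 4-[(tert-butyldimethylsilyl)oxy]-3-hydroxy-2-methylidenebutanoate (racemic)
Conditions: DABCO (0.5 equiv), 1 (3 equiv), MeOH, rt
Reagents that add atoms: none
Why: Morita–Baylis–Hillman reaction, for which α-oxygenated aldehydes are reactive acceptors; the racemic carbinol centre is removed again in step 3.

Step 2
Reactants: 3 methyl 4-[(tert-butyldimethylsilyl)oxy]-3-hydroxy-2-methylidenebutanoate
Product: 4 methyl 3-acetoxy-4-[(tert-butyldimethylsilyl)oxy]-2-methylidenebutanoate (racemic)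
Conditions: Ac2O, pyridine, DMAP (cat.), CH2Cl2, 0 °C → rt
Reagents that add atoms: acetic anhydride, CC(=O)OC(C)=O
Why: DMAP-catalysed acetylation of a secondary allylic alcohol, which turns the hydroxyl into the leaving group needed for allylic substitution.

Step 3
Reactants: 4 methyl 3-acetoxy-4-[(tert-butyldimethylsilyl)oxy]-2-methylidenebutanoate
Product: 5 methyl (E)-4-[(tert-butyldimethylsilyl)oxy]-2-[(4,4,5,5-tetramethyl-1,3,2-dioxaborolan-2-yl)methyl]but-2-enoate (CH2B cis to CH2OSi)
Conditions: B2pin2, CuCl (10 mol %), LiCl, KOAc, DMF, rt; minor alkene isomer removed by chromatography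
Reagents that add atoms: bis(pinacolato)diboron, CC1(C)OB(OC1(C)C)B1OC(C)(C)C(C)(C)O1
Why: Copper-catalysed SN2′ allylic borylation of a Baylis–Hillman acetate, in which a borylcopper species adds to the acrylate terminus and acetate leaves, and the trisubstituted alkene should form mainly with the CH2OSi group trans to the ester and therefore cis to CH2B.

Step 4
Reactants: 5 methyl (E)-4-[(tert-butyldimethylsilyl)oxy]-2-[(4,4,5,5-tetramethyl-1,3,2-dioxaborolan-2-yl)methyl]but-2-enoate; 6 3,4,5-trimethoxybenzaldehyde
Product: 8 (4R,5R)-4-{[(tert-butyldimethylsilyl)oxy]methyl}-3-methylidene-5-(3,4,5-trimethoxyphenyl)oxolan-2-one, via O-boryl homoallylic ester 7 (not isolated)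
Conditions: (R)-TRIP [(R)-3,3′-bis(2,4,6-triisopropylphenyl)-1,1′-binaphthyl-2,2′-diyl hydrogen phosphate] (10 mol %), 4 Å MS, PhMe, 0 °C → rt; then pyridinium p-toluenesulfonate (cat.), 40 °C
Reagents that add atoms: none
Why: Proposed new method: the phosphoric acid should hydrogen-bond to a boronate oxygen and to the formyl hydrogen, so that the allyl unit is transferred through a closed six-membered chair with boron on the aldehyde oxygen and the new C–C bond between the γ-carbon of 5 and the carbonyl carbon of 6; the closest known reactions are the phosphoric acid-catalysed allyl- and crotylboration of aldehydes with pinacol boronates and the acid-promoted allylboration–lactonisation of 2-(alkoxycarbonyl)allylboronates. The lactone ring then closes by 5-exo-trig acyl substitution of the boron-bound alkoxide of 7 on the neighbouring methyl ester, methoxide passing to boron. The carbinol centre (C5 of 8, R) is controlled by the catalyst, which should expose the Re face of the aldehyde with the aryl group equatorial; the centre bearing CH2OSi (C4 of 8, R) is controlled by the alkene geometry of 5, whose CH2OSi group lies cis to CH2B, must sit axial in the chair and so ends cis to the aryl group. The step needs enantioface selection, syn (cis) diastereoselection and an intact benzylic C–O bond; the first rests on the catalyst pocket, the second on the stereospecific chair, and the third on the mildness of the acid and the only modest cation-stabilising power of the 3,4,5-trimethoxyphenyl group. Aldehyde 6 has no α-hydrogen and the ester lowers the nucleophilicity of 5, so the uncatalysed background addition should be slow at this temperature and the catalysed path should dominate.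

Step 5
Reactants: 8 (4R,5R)-4-{[(tert-butyldimethylsilyl)oxy]methyl}-3-methylidene-5-(3,4,5-trimethoxyphenyl)oxolan-2-one; 9 1-iodo-2,4,5-trimethoxybenzene
Product: 10 (3E,4R,5R)-4-{[(tert-butyldimethylsilyl)oxy]methyl}-5-(3,4,5-trimethoxyphenyl)-3-[(2,4,5-trimethoxyphenyl)methylidene]oxolan-2-one
Conditions: Pd(OAc)2 (10 mol %), Et3N, DMF, 80 °C
Reagents that add atoms: none
Why: Heck arylation of an α-methylene lactone, in which the arylpalladium iodide (from oxidative addition of 9 to zerovalent palladium) adds its aryl group to the unsubstituted alkene terminus and β-hydride elimination from the new benzylic CH2 should give the conjugated (E)-benzylidene lactone without touching the two stereocentres.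

Step 6
Reactants: 10 (3E,4R,5R)-4-{[(tert-butyldimethylsilyl)oxy]methyl}-5-(3,4,5-trimethoxyphenyl)-3-[(2,4,5-trimethoxyphenyl)methylidene]oxolan-2-one
Product: 11 (3R,4R,5R)-4-{[(tert-butyldimethylsilyl)oxy]methyl}-5-(3,4,5-trimethoxyphenyl)-3-[(2,4,5-trimethoxyphenyl)methyl]oxolan-2-one
Conditions: H2 (1 atm), 5% Rh/Al2O3, EtOAc, rt
Reagents that add atoms: none
Why: Heterogeneous syn hydrogenation, in which the alkene should bind the metal on the lactone face opposite the cis CH2OSi and aryl groups, so hydrogen enters there and the new benzyl-bearing centre (C3 of the lactone, R) ends cis to both; Rh on alumina is chosen to spare the benzylic lactone C–O bond.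

Step 7
Reactants: 11 (3R,4R,5R)-4-{[(tert-butyldimethylsilyl)oxy]methyl}-5-(3,4,5-trimethoxyphenyl)-3-[(2,4,5-trimethoxyphenyl)methyl]oxolan-2-one
Product: 12 (1R,2R,3R)-2-{[(tert-butyldimethylsilyl)oxy]methyl}-1-(3,4,5-trimethoxyphenyl)-3-[(2,4,5-trimethoxyphenyl)methyl]butane-1,4-diol
Conditions: LiAlH4, THF, 0 °C
Reagents that add atoms: none
Why: Hydride reduction of the lactone to the 1,4-diol, fast enough at 0 °C that the epimerisable α-centre should not equilibrate and mild enough to leave the primary silyl ether in place.

Step 8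
Reactants: 12 (1R,2R,3R)-2-{[(tert-butyldimethylsilyl)oxy]methyl}-1-(3,4,5-trimethoxyphenyl)-3-[(2,4,5-trimethoxyphenyl)methyl]butane-1,4-diol
Product: 14 tert-butyldimethyl{[(2R,3R,4R)-2-(3,4,5-trimethoxyphenyl)-4-[(2,4,5-trimethoxyphenyl)methyl]oxolan-3-yl]methoxy}silane, via primary tosylate 13 (not isolated)
Conditions: TsCl (1.1 equiv), Et3N, DMAP (cat.), CH2Cl2, 0 °C → 40 °C
Reagents that add atoms: none
Why: Selective sulfonylation of the primary hydroxyl followed by intramolecular Williamson etherification (5-exo-tet) by the secondary benzylic hydroxyl; the benzylic C–O bond is never broken, so C2 should keep its configuration, which an acid-mediated lactol reduction could put at risk.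

Step 9
Reactants: 14 tert-butyldimethyl{[(2R,3R,4R)-2-(3,4,5-trimethoxyphenyl)-4-[(2,4,5-trimethoxyphenyl)methyl]oxolan-3-yl]methoxy}silane
Product: 15 [(2R,3R,4R)-2-(3,4,5-trimethoxyphenyl)-4-[(2,4,5-trimethoxyphenyl)methyl]oxolan-3-yl]methanol
Conditions: Bu4NF, THF, 0 °C → rt
Reagents that add atoms: none
Why: Fluoride-mediated cleavage of the primary silyl ether, to which the aryl methyl ethers and the oxolane are inert.

**Compound list**
1 | methyl acrylate | C=CC(=O)OC | starting material
2 | (tert-butyldimethylsilyloxy)acetaldehyde | CC(C)(C)[Si](C)(C)OCC=O | starting material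
3 | methyl 4-[(tert-butyldimethylsilyl)oxy]-3-hydroxy-2-methylidenebutanoate (racemic) | C=C(C(=O)OC)C(O)CO[Si](C)(C)C(C)(C)C | intermediate
4 | methyl 3-acetoxy-4-[(tert-butyldimethylsilyl)oxy]-2-methylidenebutanoate (racemic) | C=C(C(=O)OC)C(OC(C)=O)CO[Si](C)(C)C(C)(C)C | intermediate
5 | methyl (E)-4-[(tert-butyldimethylsilyl)oxy]-2-[(4,4,5,5-tetramethyl-1,3,2-dioxaborolan-2-yl)methyl]but-2-enoate | CC1(C)OB(OC1(C)C)C/C(C(=O)OC)=C\CO[Si](C)(C)C(C)(C)C | intermediate
6 | 3,4,5-trimethoxybenzaldehyde | COc1cc(C=O)cc(OC)c1OC | starting material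
7 | methyl (3R,4R)-3-{[(tert-butyldimethylsilyl)oxy]methyl}-2-methylidene-4-[(4,4,5,5-tetramethyl-1,3,2-dioxaborolan-2-yl)oxy]-4-(3,4,5-trimethoxyphenyl)butanoate (not isolated) | COC(=O)C(=C)[C@H](CO[Si](C)(C)C(C)(C)C)[C@@H](OB1OC(C)(C)C(C)(C)O1)c2cc(OC)c(OC)c(OC)c2 | intermediate
8 | (4R,5R)-4-{[(tert-butyldimethylsilyl)oxy]methyl}-3-methylidene-5-(3,4,5-trimethoxyphenyl)oxolan-2-one | C=C1C(=O)O[C@@H](c2cc(OC)c(OC)c(OC)c2)[C@H]1CO[Si](C)(C)C(C)(C)C | intermediate
9 | 1-iodo-2,4,5-trimethoxybenzene | COc1cc(OC)c(OC)cc1I | starting material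
10 | (3E,4R,5R)-4-{[(tert-butyldimethylsilyl)oxy]methyl}-5-(3,4,5-trimethoxyphenyl)-3-[(2,4,5-trimethoxyphenyl)methylidene]oxolan-2-one | COc1cc(OC)c(OC)cc1/C=C2/C(=O)O[C@@H](c3cc(OC)c(OC)c(OC)c3)[C@H]2CO[Si](C)(C)C(C)(C)C | intermediate
11 | (3R,4R,5R)-4-{[(tert-butyldimethylsilyl)oxy]methyl}-5-(3,4,5-trimethoxyphenyl)-3-[(2,4,5-trimethoxyphenyl)methyl]oxolan-2-one | COc1cc(OC)c(OC)cc1C[C@H]2C(=O)O[C@@H](c3cc(OC)c(OC)c(OC)c3)[C@H]2CO[Si](C)(C)C(C)(C)C | intermediate
12 | (1R,2R,3R)-2-{[(tert-butyldimethylsilyl)oxy]methyl}-1-(3,4,5-trimethoxyphenyl)-3-[(2,4,5-trimethoxyphenyl)methyl]butane-1,4-diol | COc1cc(OC)c(OC)cc1C[C@@H](CO)[C@H](CO[Si](C)(C)C(C)(C)C)[C@@H](O)c2cc(OC)c(OC)c(OC)c2 | intermediate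
13 | (2R,3R,4R)-3-{[(tert-butyldimethylsilyl)oxy]methyl}-4-hydroxy-4-(3,4,5-trimethoxyphenyl)-2-[(2,4,5-trimethoxyphenyl)methyl]butyl 4-methylbenzenesulfonate (not isolated) | COc1cc(OC)c(OC)cc1C[C@@H](COS(=O)(=O)c2ccc(C)cc2)[C@H](CO[Si](C)(C)C(C)(C)C)[C@@H](O)c3cc(OC)c(OC)c(OC)c3 | intermediate
14 | tert-butyldimethyl{[(2R,3R,4R)-2-(3,4,5-trimethoxyphenyl)-4-[(2,4,5-trimethoxyphenyl)methyl]oxolan-3-yl]methoxy}silane | COc1cc(OC)c(OC)cc1C[C@H]2CO[C@@H](c3cc(OC)c(OC)c(OC)c3)[C@H]2CO[Si](C)(C)C(C)(C)C | intermediate
15 | [(2R,3R,4R)-2-(3,4,5-trimethoxyphenyl)-4-[(2,4,5-trimethoxyphenyl)methyl]oxolan-3-yl]methanol | COc1cc(OC)c(OC)cc1C[C@H]1CO[C@@H](c2cc(OC)c(OC)c(OC)c2)[C@H]1CO | target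

**Step count and risks**
Total steps: 9. Longest linear sequence: 9 (from 1 and 2; aldehyde 6 and iodide 9 enter as purchased).

Steps most likely to fail:

1. Step 4. The ester-deactivated boronate may add so slowly that the catalyst no longer outpaces the unselective background addition, which would lower the enantiomeric purity. Prolonged contact with acid may ionise the benzylic C–O bond and shift material toward the trans lactone, and ring closure of the cis adduct may stall. Fallback, setting out from 5 and 6 and returning at 8: the two partners are heated without chiral acid (PhMe, 80 °C, then catalytic pyridinium p-toluenesulfonate). This is the established thermal allylboration–lactonisation of 3-substituted 2-(alkoxycarbonyl)allyl pinacol boronates; it runs through the same chair and should give the cis lactone as a racemate. That racemate is 8 together with its mirror image, the (4S,5S)-lactone F2, which arises through the enantiomeric O-boryl ester F1. The enantiomers are separated by preparative chromatography on a polysaccharide chiral stationary phase, F2 is set aside, and 8 continues with step 5.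

2. Step 5. After carbopalladation, β-hydride elimination toward the ring, or re-addition of the palladium hydride, may move the double bond into the lactone and erase the CH2OSi-bearing stereocentre. Oxidative addition of the electron-rich, ortho-substituted iodide may also be slow. Fallback, setting out from 8 and 9 and returning at 11, so that steps 5 and 6 are both replaced: iodide 9 is converted by iodine–magnesium exchange (i-PrMgCl·LiCl, THF, 0 °C → rt) into (2,4,5-trimethoxyphenyl)magnesium chloride F3. F3 is added 1,4 to lactone 8 under CuBr·SMe2 catalysis at −78 °C, a known copper-catalysed conjugate addition of arylmagnesium halides to α-methylene lactones. The resulting chloromagnesium enolate F4 is protonated at −78 °C with aqueous NH4Cl on the face opposite the CH2OSi group, which should give 11 directly.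

3. Step 6. Hydrogenolysis of the benzylic lactone C–O bond, partial saturation of an electron-rich arene on rhodium, or incomplete facial discrimination may intervene. Fallback, setting out from 10 and returning at 11: conjugate reduction with [(Ph3P)CuH]6 in moist toluene/THF at rt, a known 1,4-reduction of alkylidene lactones. Hydride is delivered to the benzylidene carbon, and the copper enolate F5 is protonated by water on the open face, opposite the CH2OSi and aryl groups, to give 11. No hydrogen gas or noble-metal surface is present, so the arenes and the benzylic C–O bond should be untouched.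

**Further compounds**
F1 | step 4 | methyl (3S,4S)-3-{[(tert-butyldimethylsilyl)oxy]methyl}-2-methylidene-4-[(4,4,5,5-tetramethyl-1,3,2-dioxaborolan-2-yl)oxy]-4-(3,4,5-trimethoxyphenyl)butanoate | COC(=O)C(=C)[C@@H](CO[Si](C)(C)C(C)(C)C)[C@H](OB1OC(C)(C)C(C)(C)O1)c2cc(OC)c(OC)c(OC)c2
F2 | step 4 | (4S,5S)-4-{[(tert-butyldimethylsilyl)oxy]methyl}-3-methylidene-5-(3,4,5-trimethoxyphenyl)oxolan-2-one | C=C1C(=O)O[C@H](c2cc(OC)c(OC)c(OC)c2)[C@@H]1CO[Si](C)(C)C(C)(C)C
F3 | step 5 | (2,4,5-trimethoxyphenyl)magnesium chloride | COc1cc(OC)c(OC)cc1[Mg]Cl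
F4 | step 5 | chloromagnesium enolate of lactone 11, {(4R,5R)-4-{[(tert-butyldimethylsilyl)oxy]methyl}-5-(3,4,5-trimethoxyphenyl)-3-[(2,4,5-trimethoxyphenyl)methyl]-4,5-dihydrofuran-2-yl}oxymagnesium chloride | COc1cc(OC)c(OC)cc1CC2=C(O[Mg]Cl)O[C@@H](c3cc(OC)c(OC)c(OC)c3)[C@H]2CO[Si](C)(C)C(C)(C)C
F5 | step 6 | copper enolate of lactone 11 (monovalent copper, triphenylphosphine-bound), {(4R,5R)-4-{[(tert-butyldimethylsilyl)oxy]methyl}-5-(3,4,5-trimethoxyphenyl)-3-[(2,4,5-trimethoxyphenyl)methyl]-4,5-dihydrofuran-2-yl}oxycopper | COc1cc(OC)c(OC)cc1CC2=C(O[Cu])O[C@@H](c3cc(OC)c(OC)c(OC)c3)[C@H]2CO[Si](C)(C)C(C)(C)C
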